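## Structural features

The target is a daucane: a cyclopentane (ring A, C1–C5) trans-fused through the C1–C5 bond to a cycloheptene (ring B, C1 and C5–C10), with C8=C9 as the only ring alkene and methyl groups on C1 and C8. Five stereocentres form one array, C10–C1–C5(–C4)–C6: the quaternary C1 lies between the angelate carbon C10 and the fusion CH (C5), and C5 lies between the isopropyl carbinol C4 and the p-anisate carbon C6. O10, the ring-A bond C1–C2, H5, O6 and the isopropyl group stand on one face; the angular methyl and the C4 hydroxyl stand on the other. The fragile groups are the angelate (Z to E with nucleophilic catalysts or base), the allylic C10–O bond, and, while C6 is a ketone, the β-hydroxy ketone C4–C5–C6 (retro-aldol) and the β,γ-placed C8=C9 bond (migration into conjugation, or loss of a C10 leaving group towards a tropone). The real difficulty is the quaternary C1, whose ring-A carbon must enter cis to the oxygen on the neighbouring C10, together with the trans fusion and the tertiary carbinol. The key step exploits that C1(CH3)–C10–C9–C8(CH3) is 2,5-dimethylfuran if the oxygen that ends on C10 starts as the furan oxygen on C1 and C8, and that C5–C6(=O)–C7 is an oxyallyl unit, so a (4+3) cycloaddition makes C1–C5, C7–C8 and all of ring B at once.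

## Logic of the disconnections

26 ⇒ 23 + 24 (through 25). The C10–O acyl bond is cut first because the Z-configured ester is the most labile group and should be made last. This removes the only isomerisable alkene. The forward step must acylate a hindered allylic alcohol next to a quaternary carbon without Z/E isomerisation and without touching the tertiary hydroxyl.

23 ⇒ 22 ⇒ 20 + 21. The Si–O bond at C10 and then the C6–O acyl bond are cut. The two secondary oxygens cannot be told apart by reactivity, so O10 stays silylated while O6 is acylated. The demand is that 20 carries one free secondary hydroxyl only.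

20 ⇒ 19. The C6–H bond is cut (reduction). C6 must be a ketone earlier for enolate chemistry, and in 19 the C4 hydroxyl can steer the hydride. The step must deliver hydride from the face of the C4 hydroxyl to give the anti-1,3-diol.

19 ⇒ 18. The C4–C5 bond is cut as an aldol retron. Ring A opens and two stereocentres disappear. The forward step needs an enolate at C5 and not at the more acidic C7, a trans ring fusion, and the hydroxyl on the face of the angular methyl.

18 ⇒ 17 ⇒ 16. The C4 ketone is masked as a ketal and the C5–Br bond is cut back to a silyl enol ether. The bromide marks C5 for regiospecific enolate formation; 16 is what a trapped conjugate addition gives.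

16 ⇒ 9 + 13 (through 14 and 15). The C1–C2 bond is cut as a conjugate-addition retron. This removes the quaternary centre and splits off the three-carbon fragment C2–C4 with its isopropyl group. The forward step must form a quaternary carbon and deliver C2 cis to O10, against the steric bias, so the free hydroxyl of 9 has to direct it.

13 ⇒ 12 ⇒ 11 ⇒ 10. C–Br, C–H (ester reduction) and the two ketal C–O bonds are cut in turn. This leads to a commercial β-keto ester and makes the homoenolate equivalent for C2–C4.

9 ⇒ 7 (through 8). The C10–O bond is cut and the oxygen is put back on C8, with the alkene returning from C8=C9 to C9=C10. This is where the bridge oxygen is relocated. The forward shift must be suprafacial, so that C10 inherits the face of C8, and must be driven, because it gives up the dienone conjugation.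

7 ⇒ 5 ⇒ 4 (through 6). The C8 oxygen is reconnected to C1 (retro-β-elimination across C5–C1) and the silyl enol ether is returned to the ketone. The result is a meso bicycle with no absolute configuration. The forward step must remove a proton from one of two enantiotopic methylenes.

4 ⇒ 1 + 2 (through 3). The C1–C5 and C7–C8 bonds are cut. Ring B falls apart into two symmetric commercial compounds. The forward step needs no regio- or stereocontrol, only a clean cycloaddition.

## Other disconnections considered

Alternative 1: The cut is C3–C4 in ring A. It leaves iodo ketone A1, a cycloheptene that already has C1, C5, C6 and C10 in final form, a 2-iodoethyl arm on C1 and an isobutyryl group on C5. In the forward step SmI2 would reduce the primary iodide and the alkylsamarium would add to the isopropyl ketone in a 5-exo Barbier closure to give bis-silyl ether A2.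
- In its favour: the closure is irreversible and has no enolate regiochemistry to go wrong. C5 is α to the ketone and can be settled trans to the C1 arm before the ring closes. Samarium chelated between the ketone and the C6 silyloxy group offers a handle on the C4 face. On these points it is the better ring-A closure, since the chosen aldol (step 11) relies on an equilibrating aldolate.
- Equal point: A2 holds the two secondary oxygens already differentiated, as 22 does.
- Against it here: the key step makes one bond and one stereocentre. A1, with four stereocentres including the quaternary C1, is the real problem and needs its own long route. A β-silyloxy ketone can also lose silanolate under single-electron conditions.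
- Comparison: on step economy the chosen plan is ahead, because its key step builds ring B, both methyl-bearing carbons and the C6 carbonyl in step 1. Mechanistically the two are complementary (one-electron organometallic addition against a cationic cycloaddition).

Alternative 2: The cut is C1–C10 and C5–C6 as a cyclobutane, followed by the C6–C10 bond of the derived diol. In the forward step the triplet of 3-methylcyclopent-2-en-1-one A3 would add to the symmetric 4-methyl-1,2-bis(trimethylsilyloxy)cyclopentene A4 to give the cis-anti-cis photoadduct A5. Desilylation and glycol cleavage would then open the four-membered ring to trione A6, with ketones at C4, C6 and C10.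
- In its favour: two steps reach the whole bicyclic carbon skeleton, and the quaternary C1 forms directly at the enone β-carbon. On both points it is better than the chosen plan, which closes ring A only at step 11 and needs a directed addition for C1.
- Equal point: the symmetric alkene removes the regiochemical question, as the symmetric furan does.
- Against it here: there is no element of absolute control, so it is racemic unless resolved or templated. The ring fusion arrives cis and must be corrected at C5, which sits between two ketones. Three ketones must be told apart. C8=C9 and the configurations at C4, C6 and C10 are all still to be made. Photochemical throughput is limited.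
- Comparison: the alternative wins on skeleton-building economy; the chosen plan wins on absolute configuration (one chiral base) and on arriving with the oxygen pattern and the alkene position already encoded.

Alternative 3: The cut is C1–C5 and C1–C10 at the carbenoid carbon C1. In the forward step a chiral copper or rhodium carbenoid from diazoketone A7 would add to the ipso–ortho bond of its arene, and the norcaradiene would open to the cycloheptatriene A8.
- In its favour: one step would make ring A, ring B and the quaternary C1 with catalyst-set absolute configuration. The arene is symmetric, so both ortho bonds are equivalent. Oxygen at C6 and C10 and the C8 methyl are in place. In bonds per step it is the best of the four plans, and it fixes C1 in the key step itself, which the chosen plan does only at step 8.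
- Against it here: α-alkyl diazoketone carbenoids are prone to 1,2-hydride shift. Ring A arrives with an unwanted ketone on C2 and nothing on C4, so the isopropyl carbinol needs a late oxidation or transposition. The triene must be reduced to leave only C8=C9. Both enol ethers must become alcohols of defined configuration, and the trans fusion must still be set.
- Comparison: the alternative is ahead on skeleton and on C1; the chosen plan is ahead on functional-group match, since the cycloadduct carries oxygen at C6 and the oxygen destined for C10.

Key step: step 1

Remark: locants C1–C10 of the target are used for all ring-B and bicyclic intermediates, CIP descriptors written with them refer to these locants, and "dauc-8-ene" means the trans-fused hydroazulene with methyl on C1 and C8, isopropyl on C4 and C8=C9.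

Remark: the sense of the enantiotopic deprotonation in step 2 is assumed to be the one drawn for the (R,R)-amide; if a first run shows the opposite sense, the (S,S)-amide is used with no other change.

## Route

Step 1
Reactants: 1 2,5-dimethylfuran; 2 1,1,3,3-tetrabromoacetone
Product: 4 (1R,5S)-1,5-dimethyl-8-oxabicyclo[3.2.1]oct-6-en-3-one (meso), via dibromo cycloadduct 3 (not isolated)
Conditions: Zn dust, B(OEt)3, THF, 0 °C to 25 °C, dark; then Zn–Cu couple, NH4Cl, MeOH, −78 °C to 25 °C
Reagents that add atoms: none
Why: Zinc removes a bromine from 2 and the zinc enolate ionises to a 1,3-dibromo-2-oxyallyl cation, which B(OEt)3 keeps from self-condensation; this is the classical reductive oxyallyl cation–furan (4+3) cycloaddition of polybromoketones. The cation adds across C2 and C5 of 1 and forms C1–C5 and C7–C8, either concerted through a compact transition state or in two fast steps through an oxygen-stabilised cation. Ring B closes by cycloaddition onto both diene termini from one face, so the furan oxygen becomes a one-atom bridge between C1 and C8 of the new seven-membered ring. The two bridgehead stereocentres are fixed relative to each other by the bridge, which allows only the cis arrangement; the bromine-bearing carbons lose their stereochemistry when zinc–copper couple and NH4Cl remove both halogens, so 4 is meso. No regio- or facial selectivity is needed because both partners are symmetric; the only selectivity required is cycloaddition over electrophilic substitution of the furan, which the methyl groups on both α-positions of 1 secure. The alkene and the ketone should survive the mild reductive debromination, and zinc replaces the toxic iron carbonyl often used for this reaction.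

Step 2
Reactants: 4 (1R,5S)-1,5-dimethyl-8-oxabicyclo[3.2.1]oct-6-en-3-one
Product: 5 (1R,5R)-1,5-dimethyl-3-(trimethylsilyloxy)-8-oxabicyclo[3.2.1]octa-2,6-diene
Conditions: (R,R)-[PhCH(CH3)]2NH, n-BuLi, LiCl, THF, −78 °C; TMSCl present before 4 is added, −100 °C; Et3N, pentane work-up
Reagents that add atoms: chlorotrimethylsilane, C[Si](C)(C)Cl
Why: Enantioselective deprotonation of a meso ketone by a twofold-symmetric chiral lithium amide with in situ silylation; the base takes a proton from one enantiotopic α-methylene, which becomes C5, so the bridgehead next to the enol ether becomes C1 and the other becomes C8. This step sets the absolute configuration of the whole route.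

Step 3
Reactants: 5 (1R,5R)-1,5-dimethyl-3-(trimethylsilyloxy)-8-oxabicyclo[3.2.1]octa-2,6-diene
Product: 7 (6R)-6-hydroxy-3,6-dimethylcyclohepta-2,4-dien-1-one, via tertiary trimethylsilyl ether 6 (not isolated)
Conditions: TMSOTf (5 mol %), CH2Cl2, −78 °C; Et3N; then citric acid, MeOH, 0 °C
Reagents that add atoms: none
Why: Lewis-acid-triggered ring opening of an oxabicyclic silyl enol ether (β-elimination across C5–C1): the activated bridge oxygen leaves C1, the enol ether becomes the C1=C5 enone and the silyl group ends on the C8 oxygen, whose configuration is untouched. Buffered methanolysis then frees the tertiary alcohol under conditions too mild for elimination to the tropone.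

Step 4
Reactants: 7 (6R)-6-hydroxy-3,6-dimethylcyclohepta-2,4-dien-1-one
Product: 9 (4R)-4-hydroxy-3,6-dimethylcyclohepta-2,5-dien-1-one, via secondary trimethylsilyl ether 8 (not isolated)
Conditions: Ph3SiOReO3 (2 mol %), BSA (1.3 equiv), Et2O, −20 °C to 0 °C; then citric acid, MeOH, 0 °C
Reagents that add atoms: none
Why: Perrhenate-catalysed 1,3-transposition of an allylic alcohol: the oxygen passes from C8 to C10 through a six-membered perrhenate ester, which in a ring can only be suprafacial, so C10 takes the face of C8 (10R) and C8=C9 becomes the trisubstituted alkene of the target. The shift gives up the dienone conjugation, so it is pulled forward by BSA, which silylates the secondary alcohol of the product much faster than the tertiary alcohol of 7; an ester at C8 is avoided because a β-acyloxy ketone with acidic C7 hydrogens would eliminate to the tropone.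

Step 5
Reactants: 10 methyl 4-methyl-3-oxopentanoate
Product: 11 methyl 2-[2-(propan-2-yl)-1,3-dioxolan-2-yl]acetate
Conditions: HOCH2CH2OH, TsOH·H2O (cat.), toluene, reflux, azeotropic removal of water
Reagents that add atoms: ethane-1,2-diol, OCCO
Why: Acid-catalysed ketalisation of the ketone of a β-keto ester; it protects the future C4 carbonyl for the organomagnesium chemistry.

Step 6
Reactants: 11 methyl 2-[2-(propan-2-yl)-1,3-dioxolan-2-yl]acetate
Product: 12 2-[2-(propan-2-yl)-1,3-dioxolan-2-yl]ethan-1-ol
Conditions: LiAlH4, THF, 0 °C; aqueous NaOH work-up
Reagents that add atoms: none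
Why: Hydride reduction of the ester to the primary alcohol; the ketal is inert to hydride and to the basic work-up.

Step 7
Reactants: 12 2-[2-(propan-2-yl)-1,3-dioxolan-2-yl]ethan-1-ol
Product: 13 2-(2-bromoethyl)-2-(propan-2-yl)-1,3-dioxolane
Conditions: CBr4, PPh3, 2,6-lutidine, CH2Cl2, 0 °C
Reagents that add atoms: tetrabromomethane, BrC(Br)(Br)Br
Why: Appel bromination of a primary alcohol; the hindered base keeps the medium neutral so the ketal survives.

Step 8
Reactants: 9 (4R)-4-hydroxy-3,6-dimethylcyclohepta-2,5-dien-1-one; 13 2-(2-bromoethyl)-2-(propan-2-yl)-1,3-dioxolane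
Product: 16 (1S,10R)-6,10-bis(tert-butyldimethylsilyloxy)-1,8-dimethyl-1-{2-[2-(propan-2-yl)-1,3-dioxolan-2-yl]ethyl}cyclohepta-5,8-diene, via Grignard reagent 14 (not isolated), via magnesium enolate 15 (not isolated)
Conditions: 13, Mg, THF, 25 °C; 9, t-BuMgCl (1.05 equiv), THF, −78 °C; 14 (2.5 equiv), −78 °C to −20 °C; TBSOTf (4 equiv), Et3N, DMPU, −78 °C to 0 °C
Reagents that add atoms: tert-butyldimethylsilyl trifluoromethanesulfonate, CC(C)(C)[Si](C)(C)OS(=O)(=O)C(F)(F)F
Why: Alkoxide-directed (chelation-controlled) conjugate addition of a Grignard reagent to a cyclic γ-hydroxy enone: the magnesium alkoxide on C10 binds the alkylmagnesium and hands the alkyl group to the neighbouring β-carbon C1 from its own face, so C2 enters cis to O10 and the methyl group goes to the other face (1S), where an undirected cuprate would add anti. TBSOTf then caps the enolate oxygen, which fixes the C5=C6 regiochemistry, and the C10 alkoxide, which must be protected for step 11.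

Step 9
Reactants: 16 (1S,10R)-6,10-bis(tert-butyldimethylsilyloxy)-1,8-dimethyl-1-{2-[2-(propan-2-yl)-1,3-dioxolan-2-yl]ethyl}cyclohepta-5,8-diene
Product: 17 (1R,10R)-5-bromo-10-(tert-butyldimethylsilyloxy)-1,8-dimethyl-1-{2-[2-(propan-2-yl)-1,3-dioxolan-2-yl]ethyl}cyclohept-8-en-6-one (both C5 epimers)
Conditions: NBS, NaHCO3, THF, −78 °C to 0 °C, dark
Reagents that add atoms: N-bromosuccinimide, BrN1C(=O)CCC1=O
Why: Electrophilic bromination of a silyl enol ether puts bromine only on C5, the carbon the enol ether marks, and not on the more acidic allylic C7; the configuration at C5 does not matter because the centre becomes an enolate again in step 11.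

Step 10
Reactants: 17 (1R,10R)-5-bromo-10-(tert-butyldimethylsilyloxy)-1,8-dimethyl-1-{2-[2-(propan-2-yl)-1,3-dioxolan-2-yl]ethyl}cyclohept-8-en-6-one
Product: 18 (1R,10R)-5-bromo-10-(tert-butyldimethylsilyloxy)-1,8-dimethyl-1-(4-methyl-3-oxopentyl)cyclohept-8-en-6-one (both C5 epimers)
Conditions: PPTS, acetone/H2O (10:1), 45 °C
Reagents that add atoms: water, O
Why: Acid-catalysed hydrolysis of the dioxolane frees the isopropyl ketone; the α-bromo ketone, the hindered allylic TBS ether and the β,γ-alkene should tolerate this weak acid.

Step 11
Reactants: 18 (1R,10R)-5-bromo-10-(tert-butyldimethylsilyloxy)-1,8-dimethyl-1-(4-methyl-3-oxopentyl)cyclohept-8-en-6-one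
Product: 19 (1S,4R,5R,10R)-10-(tert-butyldimethylsilyloxy)-4-hydroxydauc-8-en-6-one
Conditions: SmI2 (2.2 equiv), THF, −78 °C, then 20 °C; pH 7 phosphate buffer
Reagents that add atoms: none
Why: Samarium Reformatsky-type aldol: SmI2 reduces the C5–Br bond to a regiodefined samarium enolate, which adds to the C4 ketone in a 5-exo closure of ring A without any base that could move C8=C9. Trivalent samarium bridges O6 and O4 in the aldolate and so places the new hydroxyl cis to C6 on ring A; of the two chelated ketols only the trans-fused one keeps the isopropyl group away from the angular methyl, and warming should let the aldolate equilibrate by retro-aldol to that isomer.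

Step 12
Reactants: 19 (1S,4R,5R,10R)-10-(tert-butyldimethylsilyloxy)-4-hydroxydauc-8-en-6-one
Product: 20 (1S,4R,5S,6S,10R)-10-(tert-butyldimethylsilyloxy)dauc-8-ene-4,6-diol
Conditions: Me4NBH(OAc)3, MeCN/AcOH (1:1), −30 °C
Reagents that add atoms: none
Why: Evans–Saksena reduction: the C4 hydroxyl binds the triacetoxyborohydride and delivers hydride to C6 from its own face, which gives the anti-1,3-diol with the new hydroxyl on the face of H5 (6S). An external hydride would be kept off that face by the angular methyl and give the other epimer; the acidic medium also avoids retro-aldol and alkene migration.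

Step 13
Reactants: 20 (1S,4R,5S,6S,10R)-10-(tert-butyldimethylsilyloxy)dauc-8-ene-4,6-diol; 21 4-methoxybenzoyl chloride
Product: 22 (1S,4R,5S,6S,10R)-10-(tert-butyldimethylsilyloxy)-4-hydroxydauc-8-en-6-yl 4-methoxybenzoate
Conditions: pyridine, DMAP (cat.), CH2Cl2, 0 °C to 25 °C
Reagents that add atoms: none
Why: Acylation of the only secondary alcohol; the tertiary C4 hydroxyl and the silyl ether should not react.

Step 14
Reactants: 22 (1S,4R,5S,6S,10R)-10-(tert-butyldimethylsilyloxy)-4-hydroxydauc-8-en-6-yl 4-methoxybenzoate
Product: 23 (1S,4R,5S,6S,10R)-4,10-dihydroxydauc-8-en-6-yl 4-methoxybenzoate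
Conditions: HF·pyridine, pyridine, THF, 0 °C to 25 °C
Reagents that add atoms: none
Why: Fluoride cleavage of the silyl ether in a pyridine-buffered medium, which should spare the aryl ester and not ionise the allylic alcohol.

Step 15
Reactants: 23 (1S,4R,5S,6S,10R)-4,10-dihydroxydauc-8-en-6-yl 4-methoxybenzoate; 24 angelic acid [(2Z)-2-methylbut-2-enoic acid]
Product: 26 (3R,3aS,4S,8R,8aS)-3-hydroxy-6,8a-dimethyl-8-{[(2Z)-2-methylbut-2-enoyl]oxy}-3-(propan-2-yl)-1,2,3,3a,4,5,8,8a-octahydroazulen-4-yl 4-methoxybenzoate (CNP0168729.1), via mixed anhydride 25 (not isolated)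
Conditions: 24, 2,4,6-Cl3C6H2COCl, Et3N, toluene, 25 °C; then 23, 80 °C, no DMAP
Reagents that add atoms: none
Why: Yamaguchi-type esterification through the mixed anhydride: the C10 alcohol attacks the unhindered angeloyl carbonyl and not the flanked trichlorobenzoyl one. Leaving out the nucleophilic catalyst avoids the addition–elimination that turns angelate into tiglate, and the tertiary alcohol stays free.

## Compound list

1 | 2,5-dimethylfuran | Cc1ccc(C)o1 | starting material
2 | 1,1,3,3-tetrabromoacetone | BrC(Br)C(=O)C(Br)Br | starting material
3 | 2,4-dibromo-1,5-dimethyl-8-oxabicyclo[3.2.1]oct-6-en-3-one (bridgeheads as in 4, mixture of bromide stereoisomers) | C[C@@]12C=C[C@@](C)(O1)C(Br)C(=O)C2Br | intermediate (not isolated)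
4 | (1R,5S)-1,5-dimethyl-8-oxabicyclo[3.2.1]oct-6-en-3-one (meso) | C[C@@]12C=C[C@@](C)(O1)CC(=O)C2 | intermediate
5 | (1R,5R)-1,5-dimethyl-3-(trimethylsilyloxy)-8-oxabicyclo[3.2.1]octa-2,6-diene | C[C@@]12C=C[C@@](C)(O1)C=C(O[Si](C)(C)C)C2 | intermediate
6 | (6R)-3,6-dimethyl-6-(trimethylsilyloxy)cyclohepta-2,4-dien-1-one | C[C@]1(O[Si](C)(C)C)C=CC(C)=CC(=O)C1 | intermediate (not isolated)
7 | (6R)-6-hydroxy-3,6-dimethylcyclohepta-2,4-dien-1-one | C[C@]1(O)C=CC(C)=CC(=O)C1 | intermediate
8 | (4R)-3,6-dimethyl-4-(trimethylsilyloxy)cyclohepta-2,5-dien-1-one | C[Si](C)(C)O[C@@H]1C=C(C)CC(=O)C=C1C | intermediate (not isolated)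
9 | (4R)-4-hydroxy-3,6-dimethylcyclohepta-2,5-dien-1-one | O[C@@H]1C=C(C)CC(=O)C=C1C | intermediate
10 | methyl 4-methyl-3-oxopentanoate | COC(=O)CC(=O)C(C)C | starting material
11 | methyl 2-[2-(propan-2-yl)-1,3-dioxolan-2-yl]acetate | COC(=O)CC1(OCCO1)C(C)C | intermediate
12 | 2-[2-(propan-2-yl)-1,3-dioxolan-2-yl]ethan-1-ol | OCCC1(OCCO1)C(C)C | intermediate
13 | 2-(2-bromoethyl)-2-(propan-2-yl)-1,3-dioxolane | BrCCC1(OCCO1)C(C)C | intermediate
14 | {2-[2-(propan-2-yl)-1,3-dioxolan-2-yl]ethyl}magnesium bromide | Br[Mg]CCC1(OCCO1)C(C)C | intermediate (not isolated)
15 | (1S,10R) conjugate adduct as its C10 chloromagnesium alkoxide and C5=C6 bromomagnesium enolate | Cl[Mg]O[C@@H]1C=C(C)CC(O[Mg]Br)=C[C@]1(C)CCC2(OCCO2)C(C)C | intermediate (not isolated)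
16 | (1S,10R)-6,10-bis(tert-butyldimethylsilyloxy)-1,8-dimethyl-1-{2-[2-(propan-2-yl)-1,3-dioxolan-2-yl]ethyl}cyclohepta-5,8-diene (target locants; silyl enol ether at C5=C6) | CC(C)(C)[Si](C)(C)O[C@@H]1C=C(C)CC(O[Si](C)(C)C(C)(C)C)=C[C@]1(C)CCC2(OCCO2)C(C)C | intermediate
17 | (1R,10R)-5-bromo-10-(tert-butyldimethylsilyloxy)-1,8-dimethyl-1-{2-[2-(propan-2-yl)-1,3-dioxolan-2-yl]ethyl}cyclohept-8-en-6-one (target locants; both C5 epimers) | CC(C)(C)[Si](C)(C)O[C@@H]1C=C(C)CC(=O)C(Br)[C@]1(C)CCC2(OCCO2)C(C)C | intermediate
18 | (1R,10R)-5-bromo-10-(tert-butyldimethylsilyloxy)-1,8-dimethyl-1-(4-methyl-3-oxopentyl)cyclohept-8-en-6-one (target locants; both C5 epimers) | CC(C)(C)[Si](C)(C)O[C@@H]1C=C(C)CC(=O)C(Br)[C@]1(C)CCC(=O)C(C)C | intermediate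
19 | (1S,4R,5R,10R)-10-(tert-butyldimethylsilyloxy)-4-hydroxydauc-8-en-6-one (trans-fused; OH cis to the angular methyl) | CC(C)(C)[Si](C)(C)O[C@@H]1C=C(C)CC(=O)[C@@H]2[C@]1(C)CC[C@@]2(O)C(C)C | intermediate
20 | (1S,4R,5S,6S,10R)-10-(tert-butyldimethylsilyloxy)dauc-8-ene-4,6-diol | CC(C)(C)[Si](C)(C)O[C@@H]1C=C(C)C[C@H](O)[C@@H]2[C@]1(C)CC[C@@]2(O)C(C)C | intermediate
21 | 4-methoxybenzoyl chloride | COc1ccc(cc1)C(Cl)=O | starting material
22 | (1S,4R,5S,6S,10R)-10-(tert-butyldimethylsilyloxy)-4-hydroxydauc-8-en-6-yl 4-methoxybenzoate | CC(C)(C)[Si](C)(C)O[C@@H]1C=C(C)C[C@H](OC(=O)c2ccc(OC)cc2)[C@@H]2[C@]1(C)CC[C@@]2(O)C(C)C | intermediate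
23 | (1S,4R,5S,6S,10R)-4,10-dihydroxydauc-8-en-6-yl 4-methoxybenzoate | O[C@@H]1C=C(C)C[C@H](OC(=O)c2ccc(OC)cc2)[C@@H]2[C@]1(C)CC[C@@]2(O)C(C)C | intermediate
24 | angelic acid, (2Z)-2-methylbut-2-enoic acid | C/C=C(/C)C(O)=O | starting material
25 | (2Z)-2-methylbut-2-enoic 2,4,6-trichlorobenzoic anhydride | C/C=C(/C)C(=O)OC(=O)c1c(Cl)cc(Cl)cc1Cl | intermediate (not isolated)
26 | (3R,3aS,4S,8R,8aS)-3-hydroxy-6,8a-dimethyl-8-{[(2Z)-2-methylbut-2-enoyl]oxy}-3-(propan-2-yl)-1,2,3,3a,4,5,8,8a-octahydroazulen-4-yl 4-methoxybenzoate | C/C=C(/C)C(=O)O[C@@H]1C=C(C)C[C@H](OC(=O)c2ccc(OC)cc2)[C@@H]2[C@]1(C)CC[C@@]2(O)C(C)C | target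

## Step count and least certain steps

Total: 15 steps. Longest linear sequence: 12 steps (steps 1–4 and 8–15) from 1 and 2; the side chain 13 takes 3 steps (5–7) from 10.

Step 1 (key step). What may go wrong: acid- or zinc-bromide-promoted oligomerisation and electrophilic substitution of the electron-rich furan in place of cycloaddition, and incomplete or excessive reduction in the debromination. Fallback: the oxyallyl cation is made by base instead of by reduction. Setting out from 1, treatment with 1,1,3-trichloroacetone and Et3N in 2,2,2-trifluoroethanol should give the racemic 2,2-dichloro-1,5-dimethyl-8-oxabicyclo[3.2.1]oct-6-en-3-one F1, and Zn–Cu couple with NH4Cl in MeOH then removes both chlorines and returns to the route at 4.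

Step 4. What may go wrong: ionisation of the allylic perrhenate instead of the concerted shift, which would erode the configuration or end in loss of water and aromatisation to the tropone; slow turnover on the electron-poor dienone; competing silylation of the tertiary alcohol, which stalls the shift. Fallback: an allylic ester [3,3] shift under divalent palladium. Setting out from 7, acetylation without base (Ac2O, catalytic Sc(OTf)3, MeCN, −20 °C) should give (1R)-1,4-dimethyl-6-oxocyclohepta-2,4-dien-1-yl acetate F2. PdCl2(MeCN)2 (5 mol %) in THF interconverts it suprafacially with the secondary ester (1R)-2,6-dimethyl-4-oxocyclohepta-2,6-dien-1-yl acetate F3. A lipase in pH 7 buffer hydrolyses the less hindered secondary acetate and comes back to the route at 9, while recovered tertiary acetate is recycled.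

Step 8. What may go wrong: 1,2-addition to the ketone, enolisation at C7 by the basic reagent, isomerisation of the γ-hydroxy enone to a 1,4-diketone, and undirected attack from the face opposite to O10. Fallback: catalyst control in place of substrate direction. Setting out from 9, TBSCl and imidazole give (4R)-4-(tert-butyldimethylsilyloxy)-3,6-dimethylcyclohepta-2,5-dien-1-one F4. A copper-catalysed asymmetric conjugate addition of 14 (Cu(OTf)2 with a chiral N-heterocyclic carbene precursor, Et2O, −30 °C), with the enolate trapped by TBSOTf, returns to the route at 16. The ligand enantiomer has to be the one that overrides the anti preference of the silyloxy group.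

Step 11. What may go wrong: closure to the cis-fused ketol or to the C4 epimer if the aldolate does not equilibrate, protonation of the samarium enolate without C–C bond formation (plain debromination), and dehydration of the tertiary ketol. Fallback: a Lewis-acid-mediated closure of an isolated enol ether. Setting out from 18, zinc dust and TMSCl in MeCN convert the α-bromo ketone regiospecifically into the C5=C6 trimethylsilyl enol ether F5. TiCl4 in CH2Cl2 at −78 °C then effects an intramolecular Mukaiyama aldol, with titanium held between the two oxygens, and returns to the route at 19.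

Step 15. What may go wrong: Z-to-E isomerisation during activation or acyl transfer, sluggish acylation of the hindered C10 alcohol, and acyl migration from O6. Fallback: the Z-alkene is built on the molecule. Setting out from 23, DCC-mediated esterification of the C10 alcohol with 2-[bis(2,2,2-trifluoroethoxy)phosphoryl]propanoic acid gives phosphonate ester F6. A Still–Gennari olefination with acetaldehyde (KHMDS, 18-crown-6, THF, −78 °C), which is Z-selective, comes back to the route at 26.

## Further compounds

F1 | step 1 | 2,2-dichloro-1,5-dimethyl-8-oxabicyclo[3.2.1]oct-6-en-3-one (racemic, one enantiomer drawn) | C[C@@]12C=C[C@@](C)(O1)CC(=O)C2(Cl)Cl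
F2 | step 4 | (1R)-1,4-dimethyl-6-oxocyclohepta-2,4-dien-1-yl acetate | C[C@]1(OC(C)=O)C=CC(C)=CC(=O)C1
F3 | step 4 | (1R)-2,6-dimethyl-4-oxocyclohepta-2,6-dien-1-yl acetate | CC(=O)O[C@@H]1C=C(C)CC(=O)C=C1C
F4 | step 8 | (4R)-4-(tert-butyldimethylsilyloxy)-3,6-dimethylcyclohepta-2,5-dien-1-one | CC(C)(C)[Si](C)(C)O[C@@H]1C=C(C)CC(=O)C=C1C
F5 | step 11 | (1S,10R)-10-(tert-butyldimethylsilyloxy)-1,8-dimethyl-1-(4-methyl-3-oxopentyl)-6-(trimethylsilyloxy)cyclohepta-5,8-diene (target locants) | CC(C)(C)[Si](C)(C)O[C@@H]1C=C(C)CC(O[Si](C)(C)C)=C[C@]1(C)CCC(=O)C(C)C
F6 | step 15 | (1S,4R,5S,6S,10R)-10-{2-[bis(2,2,2-trifluoroethoxy)phosphoryl]propanoyloxy}-4-hydroxydauc-8-en-6-yl 4-methoxybenzoate (both epimers at the phosphonate carbon) | CC(C(=O)O[C@@H]1C=C(C)C[C@H](OC(=O)c2ccc(OC)cc2)[C@@H]2[C@]1(C)CC[C@@]2(O)C(C)C)P(=O)(OCC(F)(F)F)OCC(F)(F)F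
A1 | alternative 1 | iodo ketone: ring-B cycloheptene with C10 triethylsilyl ether, C6 tert-butyldimethylsilyl ether, 2-iodoethyl on C1 and 2-methylpropanoyl on C5 | CC[Si](CC)(CC)O[C@@H]1C=C(C)C[C@H](O[Si](C)(C)C(C)(C)C)[C@@H](C(=O)C(C)C)[C@]1(C)CCI
A2 | alternative 1 | bis-silyl ether of the triol core (C10 triethylsilyl, C6 tert-butyldimethylsilyl, C4 hydroxyl free) | CC[Si](CC)(CC)O[C@@H]1C=C(C)C[C@H](O[Si](C)(C)C(C)(C)C)[C@@H]2[C@]1(C)CC[C@@]2(O)C(C)C
A3 | alternative 2 | 3-methylcyclopent-2-en-1-one | CC1=CC(=O)CC1
A4 | alternative 2 | 4-methyl-1,2-bis(trimethylsilyloxy)cyclopent-1-ene | CC1CC(O[Si](C)(C)C)=C(O[Si](C)(C)C)C1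
A5 | alternative 2 | cis-anti-cis tricyclic photoadduct | C[C@]12CCC(=O)[C@H]1[C@]1(O[Si](C)(C)C)C[C@@H](C)C[C@]21O[Si](C)(C)C
A6 | alternative 2 | cis-fused 6,8a-dimethylhexahydroazulene-3,4,8-trione (ketones at C4, C6 and C10 of the target) | C[C@]12CCC(=O)[C@H]1C(=O)C[C@@H](C)CC2=O
A7 | alternative 3 | 2-diazo-5-(2,6-dimethoxy-4-methylphenyl)pentan-3-one | CC(=[N+]=[N-])C(=O)CCc1c(OC)cc(C)cc1OC
A8 | alternative 3 | 4,8-dimethoxy-6,8a-dimethyl-3,8a-dihydroazulen-1(2H)-one | COC1=CC(C)=CC(OC)=C2CCC(=O)[C@]12C
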